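**Strategy.** Everything rests on disconnecting ring D across D1–D6 and D4–D5. One Diels–Alder/aromatisation joins a (Z)-1,1-dimethoxy-3-silyloxybutadiene, which already carries the (3S)-chroman on its C4 terminus, to a ring-A aryl ethynyl ketone. It builds the arene and, by loss of methanol and of the silyl group, fixes its whole substitution. The step exploits the D2-OH/D4-OMe meta-dioxygenation with D3 and D6 unsubstituted: the lower chroman lands on D1 and the carbonyl that becomes C4 of the upper chroman on D5. The lower stereocentre is set earlier by asymmetric hydrogenation. Afterwards the upper chroman (C3, C4) is closed by enamine addition to an ortho-quinone methide released from ring A.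

Key step: step 11

Remark: the sense of induction in steps 3 and 17 is assigned from the usual models for (E)-2-substituted 3-aryl-acrylic acids on Ru(OAc)2(H8-BINAP) and for enamines of diarylprolinol silyl ethers; if a first run shows the opposite sense, the antipodal ligand or catalyst is taken.

**Route**

Step 1
Reactants: 1 4-(benzyloxy)-2-hydroxybenzaldehyde; 2 acrolein
Product: 3 7-(benzyloxy)-2H-chromene-3-carbaldehyde
Conditions: K2CO3, 1,4-dioxane, reflux
Reagents that add atoms: none
Why: Oxa-Michael addition of the phenoxide to acrolein and intramolecular aldol condensation onto the aryl aldehyde (domino oxa-Michael/aldol condensation) close the 2H-chromene with the formyl group on C3.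

Step 2
Reactants: 3 7-(benzyloxy)-2H-chromene-3-carbaldehyde
Product: 4 7-(benzyloxy)-2H-chromene-3-carboxylic acid
Conditions: NaClO2, NaH2PO4, 2-methyl-2-butene, t-BuOH/H2O, rt
Reagents that add atoms: sodium chlorite, [Na+].[O-]Cl=O
Why: Pinnick oxidation turns the enal into the acid while the alkene scavenger removes hypochlorite, so the styrenic double bond and the benzyl ether should survive.

Step 3
Reactants: 4 7-(benzyloxy)-2H-chromene-3-carboxylic acid
Product: 5 (3R)-7-(benzyloxy)chroman-3-carboxylic acid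
Conditions: H2 (30 bar), Ru(OAc)2[(S)-H8-BINAP] (1 mol%), MeOH/THF, 30 °C
Reagents that add atoms: none
Why: Carboxylate-directed asymmetric hydrogenation of an α,β-unsaturated acid on the ruthenium–bisphosphine complex delivers both hydrogens to one face of C3=C4 and sets C3 (R); the homogeneous catalyst should leave the benzyl ether alone.

Step 4
Reactants: 5 (3R)-7-(benzyloxy)chroman-3-carboxylic acid; 6 (trimethylsilyl)diazomethane
Product: 8 1-[(3R)-7-(benzyloxy)chroman-3-yl]-2-diazoethan-1-one, via acid chloride 7 (not isolated)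
Conditions: (COCl)2, DMF (cat.), CH2Cl2, 0 °C to rt; evaporate; then 6 (2.2 equiv), MeCN/THF, 0 °C
Reagents that add atoms: none
Why: First stage of the Arndt–Eistert homologation: the acid chloride acylates the diazoalkane carbon without added base, so the α-stereocentre is neither enolised nor turned into a ketene.

Step 5
Reactants: 8 1-[(3R)-7-(benzyloxy)chroman-3-yl]-2-diazoethan-1-one
Product: 10 2-[(3S)-7-(benzyloxy)chroman-3-yl]acetic acid, via ketene 9 (not isolated)
Conditions: PhCO2Ag (10 mol%), Et3N, THF/H2O, rt, dark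
Reagents that add atoms: water, O
Why: Silver-catalysed Wolff rearrangement: loss of nitrogen and 1,2-shift of the chromanyl carbon with retention give ketene 9, which water traps; the descriptor changes from R to S only because the priorities change.

Step 6
Reactants: 10 2-[(3S)-7-(benzyloxy)chroman-3-yl]acetic acid; 11 1,1-dimethoxyethene
Product: 13 1-[(3S)-7-(benzyloxy)chroman-3-yl]-4,4-dimethoxybut-3-en-2-one, via acid chloride 12 (not isolated)
Conditions: (COCl)2, DMF (cat.), CH2Cl2, 0 °C to rt; evaporate; then 11 (2.5 equiv), Et2O, 0 °C to rt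
Reagents that add atoms: none
Why: Acylation of a ketene acetal by an acid chloride: the nucleophilic CH2 of 11 attacks the acyl chloride and a second equivalent of 11 takes up the HCl, which should give the acylketene acetal without touching the β-stereocentre.

Step 7
Reactants: 13 1-[(3S)-7-(benzyloxy)chroman-3-yl]-4,4-dimethoxybut-3-en-2-one
Product: 14 (3Z)-4-[(3S)-7-(benzyloxy)chroman-3-yl]-1,1-dimethoxy-3-(trimethylsilyloxy)buta-1,3-diene
Conditions: TMSOTf (1.2 equiv), Et3N (2 equiv), Et2O, 0 °C; ammonium salt separated, diene used at once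
Reagents that add atoms: trimethylsilyl trifluoromethanesulfonate, C[Si](C)(C)OS(=O)(=O)C(F)(F)F
Why: Soft enolisation (O-silylation, then deprotonation of the only enolisable CH2) gives the cross-conjugated silyl dienol ether, and the Z isomer should prevail because it keeps the chromanyl group away from the ketene acetal arm.

Step 8
Reactants: 1 4-(benzyloxy)-2-hydroxybenzaldehyde
Product: 15 4-(benzyloxy)-2-(methoxymethoxy)benzaldehyde
Conditions: MOMCl, i-Pr2NEt, CH2Cl2, 0 °C to rt
Reagents that add atoms: chloromethyl methyl ether, COCCl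
Why: O-Alkylation of the phenol (Williamson-type) installs an acetal protecting group that is orthogonal to the benzyl ether and prevents later cyclisation of the ortho-oxygen onto the ynone.

Step 9
Reactants: 15 4-(benzyloxy)-2-(methoxymethoxy)benzaldehyde; 16 ethynylmagnesium bromide (HC≡CMgBr)
Product: 17 1-[4-(benzyloxy)-2-(methoxymethoxy)phenyl]prop-2-yn-1-ol (racemic)
Conditions: THF, 0 °C; then sat. aq. NH4Cl
Reagents that add atoms: none
Why: Grignard addition of the acetylide to the aldehyde gives the propargylic alcohol; its carbinol centre is racemic and is removed in step 10.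

Step 10
Reactants: 17 1-[4-(benzyloxy)-2-(methoxymethoxy)phenyl]prop-2-yn-1-ol
Product: 18 1-[4-(benzyloxy)-2-(methoxymethoxy)phenyl]prop-2-yn-1-one
Conditions: MnO2 (activated, excess), CH2Cl2, rt
Reagents that add atoms: none
Why: Activated MnO2 oxidises the doubly activated (benzylic and propargylic) alcohol selectively to the ynone under neutral conditions.

Step 11
Reactants: 14 (3Z)-4-[(3S)-7-(benzyloxy)chroman-3-yl]-1,1-dimethoxy-3-(trimethylsilyloxy)buta-1,3-diene; 18 1-[4-(benzyloxy)-2-(methoxymethoxy)phenyl]prop-2-yn-1-one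
Product: 21 {5-[(3S)-7-(benzyloxy)chroman-3-yl]-4-hydroxy-2-methoxyphenyl}[4-(benzyloxy)-2-(methoxymethoxy)phenyl]methanone, via cycloadduct 19 (not isolated), via aryl silyl ether 20 (not isolated)
Conditions: 14 (1.5 equiv), PhMe, 90 °C, sealed; then 10% aq. citric acid, THF, rt
Reagents that add atoms: none
Why: The silyl enol ether carbon C4 of 14, the terminus with the largest HOMO coefficient, bonds to the unsubstituted β-carbon of ynone 18 (D1–D6) and the ketene acetal carbon then bonds to the acyl-bearing α-carbon (D4–D5) in an asynchronous, polarised [4+2] cycloaddition that gives cyclohexa-1,4-diene 19. The closest known reaction type is the Diels–Alder/aromatisation of 1,1-dialkoxy-3-silyloxybuta-1,3-dienes with acetylenic ketones and esters, which gives 2-alkoxy-4-hydroxyaryl carbonyl compounds. Ring D is closed as a six-membered carbocycle by intermolecular [4+2] cycloaddition, both new bonds being formed between the two components. 1,4-Elimination of methanol from 19 (OMe from D4, H from D1) aromatises it to silyl ether 20, and mild acid frees the D2 phenol of 21. No stereocentre is created: the sp3 carbon D1 of 19 is transient, and the chroman C3 centre is not enolisable and takes no part. The step needs regioselectivity, which the match of the donor terminus with the ynone β-carbon secures, and an s-cis diene, which the Z enol ether secures by holding the chromanyl group on the outside.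

Step 12
Reactants: 21 {5-[(3S)-7-(benzyloxy)chroman-3-yl]-4-hydroxy-2-methoxyphenyl}[4-(benzyloxy)-2-(methoxymethoxy)phenyl]methanone
Product: 22 {4-(benzyloxy)-5-[(3S)-7-(benzyloxy)chroman-3-yl]-2-methoxyphenyl}[4-(benzyloxy)-2-(methoxymethoxy)phenyl]methanone
Conditions: BnBr, K2CO3, DMF, rt
Reagents that add atoms: benzyl bromide, BrCc1ccccc1
Why: Williamson ether synthesis on the acidic para-acyl phenol (D2) masks it so that only the ring-A phenol can later form a quinone methide.

Step 13
Reactants: 22 {4-(benzyloxy)-5-[(3S)-7-(benzyloxy)chroman-3-yl]-2-methoxyphenyl}[4-(benzyloxy)-2-(methoxymethoxy)phenyl]methanone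
Product: 23 {4-(benzyloxy)-5-[(3S)-7-(benzyloxy)chroman-3-yl]-2-methoxyphenyl}[4-(benzyloxy)-2-hydroxyphenyl]methanone
Conditions: HCl (cat.), MeOH/THF, 45 °C
Reagents that add atoms: none
Why: Acid-catalysed acetal exchange with methanol removes the MOM group (helped by the neighbouring carbonyl), while benzyl ethers and both rings are stable.

Step 14
Reactants: 23 {4-(benzyloxy)-5-[(3S)-7-(benzyloxy)chroman-3-yl]-2-methoxyphenyl}[4-(benzyloxy)-2-hydroxyphenyl]methanone
Product: 24 5-(benzyloxy)-2-[{4-(benzyloxy)-5-[(3S)-7-(benzyloxy)chroman-3-yl]-2-methoxyphenyl}(hydroxy)methyl]phenol (both carbinol epimers)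
Conditions: LiAlH4, THF, 0 °C; aq. KNaC4H4O6 (potassium sodium tartrate) work-up; used crude
Reagents that add atoms: none
Why: Hydride reduction of the diaryl ketone in an aprotic medium gives the ortho-hydroxybenzhydrol; the carbinol configuration is immaterial because this carbon becomes trigonal in step 17.

Step 15
Reactants: 25 2-hydroxy-4-methoxybenzaldehyde
Product: 26 2-(benzyloxy)-4-methoxybenzaldehyde
Conditions: BnBr, K2CO3, DMF, rt
Reagents that add atoms: benzyl bromide, BrCc1ccccc1
Why: Williamson ether synthesis protects the ring-B phenol, which would otherwise close onto the later acetaldehyde.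

Step 16
Reactants: 26 2-(benzyloxy)-4-methoxybenzaldehyde; 27 (methoxymethyl)triphenylphosphonium chloride
Product: 29 2-[2-(benzyloxy)-4-methoxyphenyl]acetaldehyde, via enol ether 28 (not isolated)
Conditions: 27, KOtBu, THF, 0 °C to rt; then 2 M aq. HCl, THF, 40 °C; used fresh
Reagents that add atoms: water, O
Why: Wittig methoxymethylenation followed by acid hydrolysis of the enol ether gives the one-carbon homologated arylacetaldehyde.

Step 17
Reactants: 24 5-(benzyloxy)-2-[{4-(benzyloxy)-5-[(3S)-7-(benzyloxy)chroman-3-yl]-2-methoxyphenyl}(hydroxy)methyl]phenol; 29 2-[2-(benzyloxy)-4-methoxyphenyl]acetaldehyde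
Product: 31 (3S,4R)-7-(benzyloxy)-3-[2-(benzyloxy)-4-methoxyphenyl]-4-{4-(benzyloxy)-5-[(3S)-7-(benzyloxy)chroman-3-yl]-2-methoxyphenyl}chroman-2-ol (both C2 anomers), via quinone methide 30 (not isolated)
Conditions: 29 (1.5 equiv), (S)-α,α-diphenylprolinol trimethylsilyl ether (20 mol%), PhCO2H (20 mol%), CH2Cl2, rt
Reagents that add atoms: none
Why: Benzoic acid dehydrates 24 to ortho-quinone methide 30 and the (E)-enamine of 29 adds through its unshielded Si face to the methide carbon (formal [4+2] annulation by enamine catalysis), which should set C3 as S and, through the trans arrangement of the two aryl groups, C4 as R; hydrolysis and lactol closure release the amine.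

Step 18
Reactants: 31 (3S,4R)-7-(benzyloxy)-3-[2-(benzyloxy)-4-methoxyphenyl]-4-{4-(benzyloxy)-5-[(3S)-7-(benzyloxy)chroman-3-yl]-2-methoxyphenyl}chroman-2-ol
Product: 32 (3S,4R)-7-(benzyloxy)-3-[2-(benzyloxy)-4-methoxyphenyl]-4-{4-(benzyloxy)-5-[(3S)-7-(benzyloxy)chroman-3-yl]-2-methoxyphenyl}chroman
Conditions: Et3SiH, BF3·OEt2, CH2Cl2, −78 to −20 °C
Reagents that add atoms: none
Why: Ionic hydrogenation: BF3 ionises the lactol to the cyclic oxocarbenium ion, which triethylsilane should reduce at low temperature before C3 can epimerise.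

Step 19
Reactants: 32 (3S,4R)-7-(benzyloxy)-3-[2-(benzyloxy)-4-methoxyphenyl]-4-{4-(benzyloxy)-5-[(3S)-7-(benzyloxy)chroman-3-yl]-2-methoxyphenyl}chroman
Product: 33 (3S,4R)-3-(2-hydroxy-4-methoxyphenyl)-4-{4-hydroxy-5-[(3S)-7-hydroxychroman-3-yl]-2-methoxyphenyl}chroman-7-ol
Conditions: H2 (1 atm), 10% Pd/C, THF/MeOH, rt
Reagents that add atoms: none
Why: Hydrogenolysis of the four benzyl ethers frees all phenols; the chroman C–O bonds and the diarylmethine C4 are not benzyl ethers and should not be cleaved.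

**Compound list**

1 | 4-(benzyloxy)-2-hydroxybenzaldehyde | O=Cc1ccc(OCc2ccccc2)cc1O | starting material
2 | acrolein | C=CC=O | starting material
3 | 7-(benzyloxy)-2H-chromene-3-carbaldehyde | O=CC1=Cc2ccc(OCc3ccccc3)cc2OC1 | intermediate
4 | 7-(benzyloxy)-2H-chromene-3-carboxylic acid | OC(=O)C1=Cc2ccc(OCc3ccccc3)cc2OC1 | intermediate
5 | (3R)-7-(benzyloxy)chroman-3-carboxylic acid | OC(=O)[C@H]1COc2cc(OCc3ccccc3)ccc2C1 | intermediate
6 | (trimethylsilyl)diazomethane | C[Si](C)(C)C=[N+]=[N-] | starting material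
7 | (3R)-7-(benzyloxy)chroman-3-carbonyl chloride | ClC(=O)[C@H]1COc2cc(OCc3ccccc3)ccc2C1 | intermediate
8 | 1-[(3R)-7-(benzyloxy)chroman-3-yl]-2-diazoethan-1-one | [N-]=[N+]=CC(=O)[C@H]1COc2cc(OCc3ccccc3)ccc2C1 | intermediate
9 | 2-[(3S)-7-(benzyloxy)chroman-3-yl]ethen-1-one (ketene) | O=C=C[C@H]1COc2cc(OCc3ccccc3)ccc2C1 | intermediate
10 | 2-[(3S)-7-(benzyloxy)chroman-3-yl]acetic acid | OC(=O)C[C@H]1COc2cc(OCc3ccccc3)ccc2C1 | intermediate
11 | 1,1-dimethoxyethene | C=C(OC)OC | starting material
12 | 2-[(3S)-7-(benzyloxy)chroman-3-yl]acetyl chloride | ClC(=O)C[C@H]1COc2cc(OCc3ccccc3)ccc2C1 | intermediate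
13 | 1-[(3S)-7-(benzyloxy)chroman-3-yl]-4,4-dimethoxybut-3-en-2-one | COC(OC)=CC(=O)C[C@H]1COc2cc(OCc3ccccc3)ccc2C1 | intermediate
14 | (3Z)-4-[(3S)-7-(benzyloxy)chroman-3-yl]-1,1-dimethoxy-3-(trimethylsilyloxy)buta-1,3-diene | COC(OC)=CC(/O[Si](C)(C)C)=C/[C@H]1COc2cc(OCc3ccccc3)ccc2C1 | intermediate
15 | 4-(benzyloxy)-2-(methoxymethoxy)benzaldehyde | COCOc1cc(OCc2ccccc2)ccc1C=O | intermediate
16 | ethynylmagnesium bromide | C#C[Mg]Br | starting material
17 | 1-[4-(benzyloxy)-2-(methoxymethoxy)phenyl]prop-2-yn-1-ol (racemic) | C#CC(O)c1ccc(OCc2ccccc2)cc1OCOC | intermediate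
18 | 1-[4-(benzyloxy)-2-(methoxymethoxy)phenyl]prop-2-yn-1-one | C#CC(=O)c1ccc(OCc2ccccc2)cc1OCOC | intermediate
19 | {3-[(3S)-7-(benzyloxy)chroman-3-yl]-6,6-dimethoxy-4-(trimethylsilyloxy)cyclohexa-1,4-dien-1-yl}[4-(benzyloxy)-2-(methoxymethoxy)phenyl]methanone (epimers at the ring sp3 carbon) | COC1(OC)C=C(O[Si](C)(C)C)C([C@H]2COc3cc(OCc4ccccc4)ccc3C2)C=C1C(=O)c1ccc(OCc2ccccc2)cc1OCOC | intermediate
20 | {5-[(3S)-7-(benzyloxy)chroman-3-yl]-2-methoxy-4-(trimethylsilyloxy)phenyl}[4-(benzyloxy)-2-(methoxymethoxy)phenyl]methanone | COc1cc(O[Si](C)(C)C)c([C@H]2COc3cc(OCc4ccccc4)ccc3C2)cc1C(=O)c1ccc(OCc2ccccc2)cc1OCOC | intermediate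
21 | {5-[(3S)-7-(benzyloxy)chroman-3-yl]-4-hydroxy-2-methoxyphenyl}[4-(benzyloxy)-2-(methoxymethoxy)phenyl]methanone | COc1cc(O)c([C@H]2COc3cc(OCc4ccccc4)ccc3C2)cc1C(=O)c1ccc(OCc2ccccc2)cc1OCOC | intermediate
22 | {4-(benzyloxy)-5-[(3S)-7-(benzyloxy)chroman-3-yl]-2-methoxyphenyl}[4-(benzyloxy)-2-(methoxymethoxy)phenyl]methanone | COc1cc(OCc2ccccc2)c([C@H]2COc3cc(OCc4ccccc4)ccc3C2)cc1C(=O)c1ccc(OCc2ccccc2)cc1OCOC | intermediate
23 | {4-(benzyloxy)-5-[(3S)-7-(benzyloxy)chroman-3-yl]-2-methoxyphenyl}[4-(benzyloxy)-2-hydroxyphenyl]methanone | COc1cc(OCc2ccccc2)c([C@H]2COc3cc(OCc4ccccc4)ccc3C2)cc1C(=O)c1ccc(OCc2ccccc2)cc1O | intermediate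
24 | 5-(benzyloxy)-2-[{4-(benzyloxy)-5-[(3S)-7-(benzyloxy)chroman-3-yl]-2-methoxyphenyl}(hydroxy)methyl]phenol (both carbinol epimers) | COc1cc(OCc2ccccc2)c([C@H]2COc3cc(OCc4ccccc4)ccc3C2)cc1C(O)c1ccc(OCc2ccccc2)cc1O | intermediate
25 | 2-hydroxy-4-methoxybenzaldehyde | COc1ccc(C=O)c(O)c1 | starting material
26 | 2-(benzyloxy)-4-methoxybenzaldehyde | COc1ccc(C=O)c(OCc2ccccc2)c1 | intermediate
27 | (methoxymethyl)triphenylphosphonium chloride | COC[P+](c1ccccc1)(c1ccccc1)c1ccccc1.[Cl-] | starting material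
28 | 2-(benzyloxy)-4-methoxy-1-(2-methoxyethenyl)benzene (E/Z mixture) | COC=Cc1ccc(OC)cc1OCc1ccccc1 | intermediate
29 | 2-[2-(benzyloxy)-4-methoxyphenyl]acetaldehyde | COc1ccc(CC=O)c(OCc2ccccc2)c1 | intermediate
30 | 3-(benzyloxy)-6-[{4-(benzyloxy)-5-[(3S)-7-(benzyloxy)chroman-3-yl]-2-methoxyphenyl}methylidene]cyclohexa-2,4-dien-1-one (ortho-quinone methide) | COc1cc(OCc2ccccc2)c([C@H]2COc3cc(OCc4ccccc4)ccc3C2)cc1C=C1C=CC(OCc2ccccc2)=CC1=O | intermediate
31 | (3S,4R)-7-(benzyloxy)-3-[2-(benzyloxy)-4-methoxyphenyl]-4-{4-(benzyloxy)-5-[(3S)-7-(benzyloxy)chroman-3-yl]-2-methoxyphenyl}chroman-2-ol (both C2 anomers) | COc1ccc([C@H]2C(O)Oc3cc(OCc4ccccc4)ccc3[C@@H]2c2cc([C@H]3COc4cc(OCc5ccccc5)ccc4C3)c(OCc3ccccc3)cc2OC)c(OCc2ccccc2)c1 | intermediate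
32 | (3S,4R)-7-(benzyloxy)-3-[2-(benzyloxy)-4-methoxyphenyl]-4-{4-(benzyloxy)-5-[(3S)-7-(benzyloxy)chroman-3-yl]-2-methoxyphenyl}chroman | COc1ccc([C@H]2COc3cc(OCc4ccccc4)ccc3[C@@H]2c2cc([C@H]3COc4cc(OCc5ccccc5)ccc4C3)c(OCc3ccccc3)cc2OC)c(OCc2ccccc2)c1 | intermediate
33 | (3S,4R)-3-(2-hydroxy-4-methoxyphenyl)-4-{4-hydroxy-5-[(3S)-7-hydroxychroman-3-yl]-2-methoxyphenyl}chroman-7-ol | COc1ccc([C@H]2COc3cc(O)ccc3[C@@H]2c2cc([C@H]3COc4cc(O)ccc4C3)c(O)cc2OC)c(O)c1 | target

**Totals**

Total step count: 19. Longest linear sequence: 14 steps (steps 1–7, 11–14, 17–19).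

**Steps most likely to fail**

1. Step 11. Bond formation at the branched, substituted diene terminus may be slower than thermal oligomerisation of the donor-deactivated ynone and conjugate addition of the liberated methanol to it, so that the ynone is used up unproductively while the diene loses its silyl group.
Fallback, setting out from diene 14 and coming back at benzhydrol 24: methyl propiolate, a small and thermally robust dienophile that can be taken in large excess, replaces the ynone (PhMe, 90 °C; then aqueous citric acid). By way of the cycloadduct methyl 3-[(3S)-7-(benzyloxy)chroman-3-yl]-6,6-dimethoxy-4-(trimethylsilyloxy)cyclohexa-1,4-diene-1-carboxylate F1 and the aryl silyl ether methyl 5-[(3S)-7-(benzyloxy)chroman-3-yl]-2-methoxy-4-(trimethylsilyloxy)benzoate F2, this should give the phenol ester methyl 5-[(3S)-7-(benzyloxy)chroman-3-yl]-4-hydroxy-2-methoxybenzoate F3. Benzylation (BnBr, K2CO3, DMF) would give methyl 4-(benzyloxy)-5-[(3S)-7-(benzyloxy)chroman-3-yl]-2-methoxybenzoate F4. LiAlH4 would give the benzylic alcohol {4-(benzyloxy)-5-[(3S)-7-(benzyloxy)chroman-3-yl]-2-methoxyphenyl}methanol F5, and MnO2 the aldehyde 4-(benzyloxy)-5-[(3S)-7-(benzyloxy)chroman-3-yl]-2-methoxybenzaldehyde F6. The C4–ring A bond is then made by ortho-selective hydroxyalkylation: the bromomagnesium phenoxide of commercial 3-(benzyloxy)phenol (EtMgBr, PhMe, rt) should add to F6 through a six-membered magnesium chelate at its free ortho position para to the benzyloxy group. This gives benzhydrol 24 directly, from which steps 17–19 follow.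

2. Step 17. The quinone methide, stabilised by three donor groups, may be too weak an electrophile for the enamine or may be attacked without enough facial discrimination, while the arylacetaldehyde is lost to self-condensation.
Fallback, setting out from benzhydrol 24 and enol ether 28 (here isolated after the Wittig stage of step 16 and enriched in the E isomer) and coming back at 32: the quinone methide is activated instead as a hydrogen-bonded ion pair by a chiral phosphoric acid, (R)-3,3'-bis(2,4,6-triisopropylphenyl)-1,1'-binaphthyl-2,2'-diyl hydrogen phosphate, whose hand is matched to the required sense. Inverse-electron-demand oxa-Diels–Alder addition of the enol ether with methoxy endo should give the 3,4-trans acetal (3S,4R)-7-(benzyloxy)-3-[2-(benzyloxy)-4-methoxyphenyl]-4-{4-(benzyloxy)-5-[(3S)-7-(benzyloxy)chroman-3-yl]-2-methoxyphenyl}-2-methoxychroman F7. Et3SiH/BF3·OEt2 then reduces the acetal carbon to give 32.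

3. Step 18. Reversible loss of the C3 proton from the oxocarbenium ion (through a 4H-chromene) would scramble C3, and the cation may be captured by one of the electron-rich arenes.
Fallback, setting out from lactol 31 and coming back at 32: NaBH4 (EtOH/THF, 0 °C) reduces the open hydroxy-aldehyde form to the diol (2S,3R)-2-[2-(benzyloxy)-4-methoxyphenyl]-3-[4-(benzyloxy)-2-hydroxyphenyl]-3-{4-(benzyloxy)-5-[(3S)-7-(benzyloxy)chroman-3-yl]-2-methoxyphenyl}propan-1-ol F8. Mitsunobu cyclisation (PPh3, DIAD, THF) of the phenol onto the primary alcohol then closes the chroman without passing through a cation.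

**Further compounds**

F1 | step 11 | methyl 3-[(3S)-7-(benzyloxy)chroman-3-yl]-6,6-dimethoxy-4-(trimethylsilyloxy)cyclohexa-1,4-diene-1-carboxylate | COC(=O)C1=CC([C@H]2COc3cc(OCc4ccccc4)ccc3C2)C(O[Si](C)(C)C)=CC1(OC)OC
F2 | step 11 | methyl 5-[(3S)-7-(benzyloxy)chroman-3-yl]-2-methoxy-4-(trimethylsilyloxy)benzoate | COC(=O)c1cc([C@H]2COc3cc(OCc4ccccc4)ccc3C2)c(O[Si](C)(C)C)cc1OC
F3 | step 11 | methyl 5-[(3S)-7-(benzyloxy)chroman-3-yl]-4-hydroxy-2-methoxybenzoate | COC(=O)c1cc([C@H]2COc3cc(OCc4ccccc4)ccc3C2)c(O)cc1OC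
F4 | step 11 | methyl 4-(benzyloxy)-5-[(3S)-7-(benzyloxy)chroman-3-yl]-2-methoxybenzoate | COC(=O)c1cc([C@H]2COc3cc(OCc4ccccc4)ccc3C2)c(OCc2ccccc2)cc1OC
F5 | step 11 | {4-(benzyloxy)-5-[(3S)-7-(benzyloxy)chroman-3-yl]-2-methoxyphenyl}methanol | OCc1cc([C@H]2COc3cc(OCc4ccccc4)ccc3C2)c(OCc2ccccc2)cc1OC
F6 | step 11 | 4-(benzyloxy)-5-[(3S)-7-(benzyloxy)chroman-3-yl]-2-methoxybenzaldehyde | O=Cc1cc([C@H]2COc3cc(OCc4ccccc4)ccc3C2)c(OCc2ccccc2)cc1OC
F7 | step 17 | (3S,4R)-7-(benzyloxy)-3-[2-(benzyloxy)-4-methoxyphenyl]-4-{4-(benzyloxy)-5-[(3S)-7-(benzyloxy)chroman-3-yl]-2-methoxyphenyl}-2-methoxychroman | COc1ccc([C@H]2C(OC)Oc3cc(OCc4ccccc4)ccc3[C@@H]2c2cc([C@H]3COc4cc(OCc5ccccc5)ccc4C3)c(OCc3ccccc3)cc2OC)c(OCc2ccccc2)c1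
F8 | step 18 | (2S,3R)-2-[2-(benzyloxy)-4-methoxyphenyl]-3-[4-(benzyloxy)-2-hydroxyphenyl]-3-{4-(benzyloxy)-5-[(3S)-7-(benzyloxy)chroman-3-yl]-2-methoxyphenyl}propan-1-ol | COc1ccc([C@@H](CO)[C@H](c2ccc(OCc3ccccc3)cc2O)c2cc([C@H]3COc4cc(OCc5ccccc5)ccc4C3)c(OCc3ccccc3)cc2OC)c(OCc2ccccc2)c1
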